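(The numbers in the tables were computed on assumed constants.)

How much product will a flask of 2.0 M starting material hold after 5.0 min with the gas phase held as in the alder run, and how near saturation will its solution stand?

- alder: starting material 1 M; gas phase 75 mM (held); run made earlier
- flask: starting material 2.0 M; gas phase 75 mM (held); time 5.0 min

- alder (time / min: product / %): 0.200: 2.9; 0.667: 13.2; 1.00: 19.2; 1.50: 24.4; 2.50: 32.1; 3.00: 32.3; 4.00: 33.1

(each reading ± 1 percentage point)

- at the start none of the gas phase is in solution

1. product at 5.0 min, in percent of the starting material charged
2. concentration of dissolved gas in solution at 5.0 min, in percent of saturation

At the bench you would call the dissolved gas the limiting reagent. A solution saturated at 75 mM against 1 M of starting material then caps the alder run at a yield of 7.50%. But the balance of dissolved gas has an inflow from the held gas phase, so that cap counts a single filling of the solution. The alder readings cross this border early, with 13.2% at 0.667 min.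

Watch something else instead: the plateau ratio, product per starting material left at the flat end of the curve, here 0.495, read in the alder run at 4.00 min and carrying the scatter of that reading. From 2.50 min on, the alder readings run from 32.1% to 33.1%, about the scatter of 1 percentage point. At the same saturation I expect the same ratio in this flask, which gives 33.1%, provided it arrives in time. That much product stands for 8.83 fillings of its solution.

The forecast says 31% and 96%, reasoning that “the plateau fraction should be about the same”. Its yield stands 2.1 points below mine.

The flask gives 33.6% and 85.4%, and it holds 0.0754 M of homo dimer at 5.00 min.

    gas phase ⇌ dissolved gas, rate k1*(csat - [dissolved gas]) (kL = 0.110 s⁻¹)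
    starting material + dissolved gas ⇌ product (K = 8.10 M⁻¹, k = 0.170 M⁻¹ s⁻¹)
    2 dissolved gas → homo dimer (k = 0.100 M⁻¹ s⁻¹)

Product per starting material left in this flask is 0.506, beside the 0.495 carried from the alder run. The curve of this flask flattens mainly because product falls back to starting material and dissolved gas: at 5.0 min the run without that step reaches 74.8% instead of 33.6%, the mark of thermodynamic control. For the neighbouring flask with 0.80 M of starting material, the ratio 0.495 gives 33.1%, and the computed run gives 35.0% at 5.00 min.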